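**Retrosynthetic overview**

1. The target is read as epicatechin-(4β→8)-epigallocatechin 3-O-gallate: upper unit rings A/C/B (2R,3R,4R), lower unit rings D/F/E (2R,3R), galloyl ring G. All thirteen hydroxyls are carried as benzyl ethers and freed last by hydrogenolysis.
2. Key disconnection: the lower pyran ring F (lower-unit O1, C2, C3, C4, C4a, C8a) is opened by retro-[4+2] into an o-quinone methide on ring D and a (Z)-2-arylvinyl gallate. The dienophile brings ring E, ring G, the ester and the cis C2/C3 pair in one operation.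
3. Enabling feature: lower-unit C4 is an unsubstituted CH2 on C4a, ortho to O1–C8a of the phloroglucinol ring D (a latent o-quinone methide), and C2 (aryl) and C3 (O-galloyl) are cis, i.e. the two ends of a Z enol ester.
4. The quinone methide precursor is a salicyl alcohol, made by ortho-formylation and reduction of the phenol from a 4β-selective Friedel–Crafts coupling of C4-activated perbenzyl epicatechin with 3,5-bis(benzyloxy)phenol. The dienophile comes from [RuCl2(p-cymene)]2-catalysed Z-selective addition of the protected gallic acid to the aryl alkyne.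
5. Ring order: rings A, C, B (chiral pool) and D, E, G (aromatic building blocks) are bought; ring F is the only ring built and is closed last.

Key step: step 9

Remark: 3,5-bis(benzyloxy)phenol, 3,4,5-tris(benzyloxy)benzaldehyde and 3,4,5-tris(benzyloxy)benzoic acid are taken as purchasable. "Upper-unit" locants refer to the epicatechin part, "lower-unit" locants to the gallate-bearing part.

**Route**

Step 1
Reactants: 1 (−)-epicatechin
Product: 2 5,7,3',4'-tetra-O-benzyl-(−)-epicatechin
Conditions: BnBr (4.4 equiv), K2CO3, DMF, 0 °C to rt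
Reagents that add atoms: benzyl bromide, BrCc1ccccc1
Why: Williamson etherification with a carbonate base should alkylate the four phenols and leave the secondary alcohol and both stereocenters untouched.

Step 2
Reactants: 2 5,7,3',4'-tetra-O-benzyl-(−)-epicatechin
Product: 3 3,5,7,3',4'-penta-O-benzyl-(−)-epicatechin
Conditions: NaH, BnBr, DMF, 0 °C to rt
Reagents that add atoms: benzyl bromide, BrCc1ccccc1
Why: Williamson etherification of the C3 alkoxide; with no free phenol left the pyran cannot open, so the 2,3-cis centers should be retained, and the upper 3-OH is masked by a group that leaves in the final hydrogenolysis.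

Step 3
Reactants: 3 3,5,7,3',4'-penta-O-benzyl-(−)-epicatechin
Product: 4 4β-(2-ethoxyethoxy)-3,5,7,3',4'-penta-O-benzylepicatechin
Conditions: DDQ (2 equiv), 2-ethoxyethanol, CH2Cl2, rt
Reagents that add atoms: 2-ethoxyethanol, CCOCCO
Why: DDQ-mediated benzylic oxidation at C4 (activated by the oxygens of ring A) with capture by the alcohol on the β-face, anti to the 3-benzyloxy and 2-aryl groups; the new C4 center is only a leaving group and is ionised again in step 4.

Step 4
Reactants: 4 4β-(2-ethoxyethoxy)-3,5,7,3',4'-penta-O-benzylepicatechin; 5 3,5-bis(benzyloxy)phenol (3 equiv)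
Product: 6 3,5-bis(benzyloxy)-2-(penta-O-benzylepicatechin-4β-yl)phenol
Conditions: TMSOTf (0.2 equiv), CH2Cl2, −78 to −40 °C; NaHCO3 quench
Reagents that add atoms: none
Why: Lewis-acid-mediated Friedel–Crafts alkylation by the C4 cation; the phenol should react ortho to its free hydroxyl (less hindered than the carbon between two benzyloxy groups) and on the β-face, trans to the 3-benzyloxy and 2-aryl groups, which sets upper-unit C4 (3,4-trans) and places the future O1 next to the future C8 of the lower unit.

Step 5
Reactants: 6 3,5-bis(benzyloxy)-2-(penta-O-benzylepicatechin-4β-yl)phenol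
Product: 7 4,6-bis(benzyloxy)-2-hydroxy-3-(penta-O-benzylepicatechin-4β-yl)benzaldehyde
Conditions: MgCl2 (3 equiv), Et3N (6 equiv), (CH2O)n, THF/MeCN, 70 °C; cold dilute acid work-up
Reagents that add atoms: paraformaldehyde (formaldehyde), C=O
Why: MgCl2-mediated ortho-formylation of phenols (Casnati–Skattebøl) reacts only ortho to the free hydroxyl, and only one ortho position is open, so the carbon that becomes lower-unit C4 should land on the future C4a.

Step 6
Reactants: 7 4,6-bis(benzyloxy)-2-hydroxy-3-(penta-O-benzylepicatechin-4β-yl)benzaldehyde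
Product: 8 3,5-bis(benzyloxy)-2-(hydroxymethyl)-6-(penta-O-benzylepicatechin-4β-yl)phenol
Conditions: NaBH4 (1.2 equiv), THF/i-PrOH, 0 °C; pH 7 buffer work-up, used crude
Reagents that add atoms: none
Why: borohydride reduction of the aldehyde to the salicyl alcohol, kept cold, short and neutral because this electron-rich o-hydroxybenzyl alcohol ionises easily.

Step 7
Reactants: 9 3,4,5-tris(benzyloxy)benzaldehyde
Product: 10 1,2,3-tris(benzyloxy)-5-ethynylbenzene
Conditions: dimethyl (1-diazo-2-oxopropyl)phosphonate, K2CO3, MeOH/THF, rt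
Reagents that add atoms: dimethyl (1-diazo-2-oxopropyl)phosphonate, CC(=O)C(=[N+]=[N-])P(=O)(OC)OC
Why: Seyferth–Gilbert homologation in the Ohira–Bestmann variant, well suited to a non-enolisable aryl aldehyde.

Step 8
Reactants: 10 1,2,3-tris(benzyloxy)-5-ethynylbenzene; 11 3,4,5-tris(benzyloxy)benzoic acid
Product: 12 (Z)-2-[3,4,5-tris(benzyloxy)phenyl]ethenyl 3,4,5-tris(benzyloxy)benzoate
Conditions: [RuCl2(p-cymene)]2 (2 mol %), P(4-ClC6H4)3 (6 mol %), DMAP (8 mol %), toluene, 60 °C
Reagents that add atoms: none
Why: [RuCl2(p-cymene)]2-catalysed anti-Markovnikov addition of a carboxylic acid to a terminal alkyne through a metal vinylidene, which with this phosphine and DMAP should give the Z enol ester.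

Step 9
Reactants: 8 3,5-bis(benzyloxy)-2-(hydroxymethyl)-6-(penta-O-benzylepicatechin-4β-yl)phenol; 12 (Z)-2-[3,4,5-tris(benzyloxy)phenyl]ethenyl 3,4,5-tris(benzyloxy)benzoate (2 equiv)
Product: 14 trideca-O-benzyl-[epicatechin-(4β→8)-epigallocatechin 3-O-gallate], via o-quinone methide 13 (not isolated)
Conditions: TRIP (10 mol %, as whichever enantiomer delivers the 2R,3R lower unit), 4 Å molecular sieves, toluene/CH2Cl2, −20 °C to rt, slow addition of 8
Reagents that add atoms: none
Why: Proposed new method: the chiral phosphoric acid TRIP should dehydrate the electron-rich salicyl alcohol 8 to the o-quinone methide 13, the water being taken up by the sieves, and stay hydrogen-bonded to its oxygen while the Z enol ester 12 adds in a concerted, asynchronous inverse-electron-demand oxa-[4+2] cycloaddition in which the lower-unit C3–C4 bond leads and the O1–C2 bond follows; the closest known reaction types are the chiral-phosphoric-acid-catalysed hetero-Diels–Alder reactions of o-quinone methides from o-hydroxybenzyl alcohols with electron-rich alkenes (2-vinylphenols, enamides, vinyl sulfides) and the stereospecific thermal cycloadditions of o-quinone methides with β-substituted styrenes, whereas a β-acyloxystyrene partner and catalyst control over a methide-unsubstituted quinone methide have not been shown. Ring F is closed as a six-membered ring by this [4π+2π] cycloaddition, suprafacial on the dienophile, through the two new bonds C3–C4 and O1–C2. The cis relation of lower-unit C2 and C3 is controlled by the Z geometry of 12, which a concerted addition transfers unchanged, and their absolute configuration (2R,3R) by the dienophile face selected inside the chiral phosphate–quinone methide complex, acting together with the resident upper unit on C8 (double stereodifferentiation). The step needs four selectivities: the quinone methide must form on the oxygen next to C8, which is secured because O5 and O7 of ring D are benzylated and only that phenol is free, so the 4→8 constitution cannot drift to 4→6; the aryl-bearing carbon must bond to oxygen, which follows from the benzylic carbon carrying the developing positive charge better (tris(benzyloxy)phenyl against a poorly donating acyloxy group); the Z geometry must survive, which the low temperature and the hydrogen-bonded transition state favour; and the dienophile must outcompete alkylation of the electron-rich arenes, which the excess of 12 and the slow addition of 8 address.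

Step 10
Reactants: 14 trideca-O-benzyl-[epicatechin-(4β→8)-epigallocatechin 3-O-gallate]
Product: 15 epicatechin-(4β→8)-epigallocatechin 3-O-gallate (target)
Conditions: H2 (1 atm), Pd(OH)2/C, THF/MeOH/H2O, rt; filtration, Sephadex LH-20
Reagents that add atoms: none
Why: hydrogenolysis of all thirteen benzyl ethers, under which the gallate ester, the interflavan bond and the five stereocenters should stay intact.

**Compound list**

1 | (−)-epicatechin, (2R,3R)-2-(3,4-dihydroxyphenyl)chromane-3,5,7-triol | O[C@@H]1Cc2c(O)cc(O)cc2O[C@@H]1c1ccc(O)c(O)c1 | starting material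
2 | 5,7,3',4'-tetra-O-benzyl-(−)-epicatechin | O[C@@H]1Cc2c(OCc3ccccc3)cc(OCc3ccccc3)cc2O[C@@H]1c1ccc(OCc2ccccc2)c(OCc2ccccc2)c1 | intermediate
3 | 3,5,7,3',4'-penta-O-benzyl-(−)-epicatechin | c1ccccc1CO[C@@H]1Cc2c(OCc3ccccc3)cc(OCc3ccccc3)cc2O[C@@H]1c1ccc(OCc2ccccc2)c(OCc2ccccc2)c1 | intermediate
4 | 4β-(2-ethoxyethoxy)-3,5,7,3',4'-penta-O-benzylepicatechin (2,3-cis, 3,4-trans) | CCOCCO[C@H]1c2c(OCc3ccccc3)cc(OCc3ccccc3)cc2O[C@H](c2ccc(OCc3ccccc3)c(OCc3ccccc3)c2)[C@@H]1OCc1ccccc1 | intermediate
5 | 3,5-bis(benzyloxy)phenol | Oc1cc(OCc2ccccc2)cc(OCc2ccccc2)c1 | starting material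
6 | 3,5-bis(benzyloxy)-2-(penta-O-benzylepicatechin-4β-yl)phenol | Oc1cc(OCc2ccccc2)cc(OCc2ccccc2)c1[C@H]1c2c(OCc3ccccc3)cc(OCc3ccccc3)cc2O[C@H](c2ccc(OCc3ccccc3)c(OCc3ccccc3)c2)[C@@H]1OCc1ccccc1 | intermediate
7 | 4,6-bis(benzyloxy)-2-hydroxy-3-(penta-O-benzylepicatechin-4β-yl)benzaldehyde | Oc1c(C=O)c(OCc2ccccc2)cc(OCc2ccccc2)c1[C@H]1c2c(OCc3ccccc3)cc(OCc3ccccc3)cc2O[C@H](c2ccc(OCc3ccccc3)c(OCc3ccccc3)c2)[C@@H]1OCc1ccccc1 | intermediate
8 | 3,5-bis(benzyloxy)-2-(hydroxymethyl)-6-(penta-O-benzylepicatechin-4β-yl)phenol | Oc1c(CO)c(OCc2ccccc2)cc(OCc2ccccc2)c1[C@H]1c2c(OCc3ccccc3)cc(OCc3ccccc3)cc2O[C@H](c2ccc(OCc3ccccc3)c(OCc3ccccc3)c2)[C@@H]1OCc1ccccc1 | intermediate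
9 | 3,4,5-tris(benzyloxy)benzaldehyde | O=Cc1cc(OCc2ccccc2)c(OCc2ccccc2)c(OCc2ccccc2)c1 | starting material
10 | 1,2,3-tris(benzyloxy)-5-ethynylbenzene | C#Cc1cc(OCc2ccccc2)c(OCc2ccccc2)c(OCc2ccccc2)c1 | intermediate
11 | 3,4,5-tris(benzyloxy)benzoic acid | OC(=O)c1cc(OCc2ccccc2)c(OCc2ccccc2)c(OCc2ccccc2)c1 | starting material
12 | (Z)-2-[3,4,5-tris(benzyloxy)phenyl]ethenyl 3,4,5-tris(benzyloxy)benzoate | O=C(O/C=C\c1cc(OCc2ccccc2)c(OCc2ccccc2)c(OCc2ccccc2)c1)c1cc(OCc2ccccc2)c(OCc2ccccc2)c(OCc2ccccc2)c1 | intermediate
13 | o-quinone methide, 3,5-bis(benzyloxy)-6-methylidene-2-(penta-O-benzylepicatechin-4β-yl)cyclohexa-2,4-dien-1-one | C=C1C(=O)C([C@H]2c3c(OCc4ccccc4)cc(OCc4ccccc4)cc3O[C@H](c3ccc(OCc4ccccc4)c(OCc4ccccc4)c3)[C@@H]2OCc2ccccc2)=C(OCc2ccccc2)C=C1OCc1ccccc1 | intermediate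
14 | trideca-O-benzyl-[epicatechin-(4β→8)-epigallocatechin 3-O-gallate] | O=C(O[C@@H]1Cc2c(OCc3ccccc3)cc(OCc3ccccc3)c([C@H]3c4c(OCc5ccccc5)cc(OCc5ccccc5)cc4O[C@H](c4ccc(OCc5ccccc5)c(OCc5ccccc5)c4)[C@@H]3OCc3ccccc3)c2O[C@@H]1c1cc(OCc2ccccc2)c(OCc2ccccc2)c(OCc2ccccc2)c1)c1cc(OCc2ccccc2)c(OCc2ccccc2)c(OCc2ccccc2)c1 | intermediate
15 | epicatechin-(4β→8)-epigallocatechin 3-O-gallate (upper unit 2R,3R,4R; lower unit 2R,3R) | O=C(O[C@@H]1Cc2c(O)cc(O)c([C@H]3c4c(O)cc(O)cc4O[C@H](c4ccc(O)c(O)c4)[C@@H]3O)c2O[C@@H]1c1cc(O)c(O)c(O)c1)c1cc(O)c(O)c(O)c1 | target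

**Step count and risks**

Total: 10 steps. Longest linear sequence: 8 steps (1 → 2 → 3 → 4 → 6 → 7 → 8 → 14 → 15); steps 7 and 8 build the dienophile in parallel.

Step 9 (proposed new method) is the riskiest. The chiral acid may fail to discriminate the two faces of the dienophile, a stepwise cationic pathway may erode the cis relationship, and the quinone methide may be lost to alkylation of electron-rich arenes. The fallback uses known chemistry, sets out from 4 and comes back at 14. Commercial (−)-epigallocatechin gallate is perbenzylated (BnBr, K2CO3, DMF) to octa-O-benzyl-(−)-epigallocatechin gallate F1. F1 (3 equiv) is then condensed with 4 under TMSOTf in CH2Cl2 at −78 °C, the standard Lewis-acid coupling of a C4-activated flavan with a benzylated flavan-3-ol gallate. Attack by C8 of F1 on the β-face of the C4 cation should give 14 directly, with the lower pyran ring and its two stereocenters taken from the chiral pool instead of being built.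

Step 4 is second. The cation may attack the carbon para to the free hydroxyl (between the two benzyloxy groups), or the phenol may be alkylated twice. The fallback sets out from 4 and comes back at 8. Commercial 5,7-dihydroxy-2,2-dimethyl-4H-1,3-benzodioxin-4-one is dibenzylated (BnBr, K2CO3) to 5,7-bis(benzyloxy)-2,2-dimethyl-4H-1,3-benzodioxin-4-one F2. In this ring-tied nucleophile C8 is flanked by the ring oxygen as in a flavan, while the other free carbon lies between two benzyloxy groups, and the phenol oxygen and the future C4 carbon are already in place. TMSOTf-mediated coupling with 4 should give the C8-linked 4β adduct 5,7-bis(benzyloxy)-2,2-dimethyl-8-(penta-O-benzylepicatechin-4β-yl)-4H-1,3-benzodioxin-4-one F3. LiAlH4 reduction of the acetonide ester (THF, 0 °C) then releases salicyl alcohol 8, so steps 5 and 6 are bypassed as well.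

Step 8 is third. Leakage to the E isomer or to Markovnikov addition would carry 2,3-trans or constitutional impurities into step 9. The fallback sets out from 10 and comes back at 12. [Rh(cod)Cl]2-catalysed trans-hydroboration of 10 with pinacolborane (P(iPr)3, Et3N, cyclohexane) should give the Z alkenyl boronate 2-[(Z)-2-(3,4,5-tris(benzyloxy)phenyl)ethenyl]-4,4,5,5-tetramethyl-1,3,2-dioxaborolane F4. KHF2 converts it into potassium (Z)-trifluoro[2-(3,4,5-tris(benzyloxy)phenyl)ethenyl]borate F5. Cu(OAc)2-catalysed oxidative coupling of F5 with acid 11 (DMAP, O2, molecular sieves; Chan–Lam type C–O coupling) should then form the enol ester with retention of the Z geometry, giving 12.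

**Further compounds**

F1 | step 9 | octa-O-benzyl-(−)-epigallocatechin gallate | O=C(O[C@@H]1Cc2c(OCc3ccccc3)cc(OCc3ccccc3)cc2O[C@@H]1c1cc(OCc2ccccc2)c(OCc2ccccc2)c(OCc2ccccc2)c1)c1cc(OCc2ccccc2)c(OCc2ccccc2)c(OCc2ccccc2)c1
F2 | step 4 | 5,7-bis(benzyloxy)-2,2-dimethyl-4H-1,3-benzodioxin-4-one | CC1(C)OC(=O)c2c(OCc3ccccc3)cc(OCc3ccccc3)cc2O1
F3 | step 4 | 5,7-bis(benzyloxy)-2,2-dimethyl-8-(penta-O-benzylepicatechin-4β-yl)-4H-1,3-benzodioxin-4-one | CC1(C)OC(=O)c2c(OCc3ccccc3)cc(OCc3ccccc3)c([C@H]3c4c(OCc5ccccc5)cc(OCc5ccccc5)cc4O[C@H](c4ccc(OCc5ccccc5)c(OCc5ccccc5)c4)[C@@H]3OCc3ccccc3)c2O1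
F4 | step 8 | 2-[(Z)-2-(3,4,5-tris(benzyloxy)phenyl)ethenyl]-4,4,5,5-tetramethyl-1,3,2-dioxaborolane | CC1(C)OB(/C=C\c2cc(OCc3ccccc3)c(OCc3ccccc3)c(OCc3ccccc3)c2)OC1(C)C
F5 | step 8 | potassium (Z)-trifluoro[2-(3,4,5-tris(benzyloxy)phenyl)ethenyl]borate | [K+].F[B-](F)(F)/C=C\c1cc(OCc2ccccc2)c(OCc2ccccc2)c(OCc2ccccc2)c1
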